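## Retrosynthetic overview

- The six-membered ring is formed last, by a 7→6 ring contraction. A dienolate of silyl-protected dehydrozingerone adds to an α-chloro-cycloheptenone and the aryl-bearing ring carbon shifts 1,2 onto the C–Cl carbon. This closes the cyclohexene, attaches the diketone chain and sets the acyl-bearing centre by inversion.
- The chloro ketone comes from a 7-aryl-cyclohepta-2,4-dienone by Rh-catalysed asymmetric 1,4-arylation and α-chlorination, which fixes the absolute configuration; the enolisable α-aryl centre is set by equilibration.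
- The dienone comes from cyclohept-4-en-1-one by Pd α-arylation and Saegusa oxidation; the seven-membered ring is bought, not made.
- All three arenes come from catechol through 4-bromoguaiacol; the enone arm comes from a Heck reaction with methyl vinyl ketone.

Assumption: cyclohept-4-en-1-one is a catalogue chemical; the target is drawn as the enol tautomer of the given SMILES.

## Route

Step 1
Reactants: 1 catechol
Product: 2 guaiacol (2-methoxyphenol)
Conditions: MeI (1.0 equiv), K2CO3 (1.0 equiv), acetone, 56 °C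
Reagents that add atoms: iodomethane (MeI), CI
Why: Williamson O-methylation with one equivalent of MeI gives mainly the mono-ether, which is separated from veratrole (neutral) and catechol (water-soluble) by pH-controlled extraction; no stereocentre.

Step 2
Reactants: 2 guaiacol
Product: 3 4-bromo-2-methoxyphenol
Conditions: NBS (1.0 equiv), MeCN, 0 → 23 °C
Reagents that add atoms: N-bromosuccinimide (NBS), O=C1CCC(=O)N1Br
Why: Electrophilic aromatic bromination goes para to the free hydroxyl, the strongest director; no stereocentre.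

Step 3
Reactants: 3 4-bromo-2-methoxyphenol
Product: 4 4-bromo-1,2-dimethoxybenzene
Conditions: MeI (1.5 equiv), K2CO3, acetone, 56 °C
Reagents that add atoms: iodomethane (MeI), CI
Why: Williamson etherification of the remaining phenol; no stereocentre.

Step 4
Reactants: 3 4-bromo-2-methoxyphenol
Product: 5 (4-bromo-2-methoxyphenoxy)triisopropylsilane
Conditions: TIPSCl, imidazole, DMF, 23 °C
Reagents that add atoms: chlorotriisopropylsilane (TIPSCl), CC(C)[Si](Cl)(C(C)C)C(C)C
Why: Imidazole-promoted silylation of the phenol; the triisopropylsilyl ether survives alkoxide and amide bases, Pd, Rh, NCS and acid, and is removed by fluoride.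

Step 5
Reactants: 5 (4-bromo-2-methoxyphenoxy)triisopropylsilane; 6 methyl vinyl ketone
Product: 7 (E)-4-[3-methoxy-4-(triisopropylsilyloxy)phenyl]but-3-en-2-one
Conditions: Pd(OAc)2 (2 mol%), P(o-tol)3 (5 mol%), Et3N, MeCN, 80 °C
Reagents that add atoms: none
Why: Mizoroki–Heck arylation of the electron-poor terminal alkene; syn insertion and syn β-hydride elimination give the E-enone.

Step 6
Reactants: 8 cyclohept-4-en-1-one (2 equiv); 5 (4-bromo-2-methoxyphenoxy)triisopropylsilane
Product: 9 2-[3-methoxy-4-(triisopropylsilyloxy)phenyl]cyclohept-4-en-1-one (racemic)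
Conditions: Pd(OAc)2 (2 mol%), XPhos (4 mol%), NaOtBu (1.3 equiv), toluene, 70 °C
Reagents that add atoms: none
Why: Buchwald–Hartwig-type Pd-catalysed α-arylation of the symmetrical ketone enolate (excess ketone suppresses diarylation); the new centre is enolisable and is left racemic here, to be set in step 8.

Step 7
Reactants: 9 2-[3-methoxy-4-(triisopropylsilyloxy)phenyl]cyclohept-4-en-1-one
Product: 12 7-[3-methoxy-4-(triisopropylsilyloxy)phenyl]cyclohepta-2,4-dien-1-one (racemic), via lithium enolate 10 (not isolated), via trimethylsilyl enol ether 11 (not isolated)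
Conditions: LiN(iPr)2 (1.1 equiv), THF, −78 °C; TMSCl; then Pd(OAc)2 (10 mol%), O2 (1 atm), DMSO, 23 °C
Reagents that add atoms: none
Why: The hindered amide deprotonates the CH2 kinetically rather than the aryl-bearing CH, and Saegusa–Ito dehydrogenation (aerobic catalytic variant) of the regiodefined enol silane puts the new enone in conjugation with the ring alkene; the aryl-bearing centre is untouched.

Step 8
Reactants: 12 7-[3-methoxy-4-(triisopropylsilyloxy)phenyl]cyclohepta-2,4-dien-1-one; 4 4-bromo-1,2-dimethoxybenzene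
Product: 17 (2R,3R,7R)-2-chloro-3-(3,4-dimethoxyphenyl)-7-[3-methoxy-4-(triisopropylsilyloxy)phenyl]cyclohept-4-en-1-one, via aryllithium 13 (not isolated), via arylzinc chloride 14 (not isolated), via trimethylsilyl enol ether 15 (not isolated), via C7-epimeric chloro ketone 16 (not isolated)
Conditions: 4, n-BuLi, THF, −78 °C; ZnCl2, 0 °C; then 12, TMSCl, [RhCl((S)-binap)]2 (1.5 mol%), 20 °C; NCS, 0 °C; crude: TsOH·H2O (20 mol%), MeCN, 40 °C
Reagents that add atoms: N-chlorosuccinimide (NCS), O=C1CCC(=O)N1Cl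
Why: Hayashi-type Rh/binap asymmetric conjugate arylation with ArZnCl/TMSCl adds 1,4 to the δ-substituted dienone and sets C3 (with (S)-binap, the facial sense that gives (S)-3-arylcycloheptanones from cyclohept-2-enone); NCS then attacks the enol silane anti to the new C3 aryl (2,3-trans); acid-catalysed enolisation toward the aryl-bearing C7 equilibrates it to the 2,7-cis isomer with all three groups pseudo-equatorial, and the minor epimer is recycled.

Step 9
Reactants: 17 (2R,3R,7R)-2-chloro-3-(3,4-dimethoxyphenyl)-7-[3-methoxy-4-(triisopropylsilyloxy)phenyl]cyclohept-4-en-1-one; 7 (E)-4-[3-methoxy-4-(triisopropylsilyloxy)phenyl]but-3-en-2-one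
Product: 21 (2Z,4E)-1-[(1S,2S,6S)-2-(3,4-dimethoxyphenyl)-6-(4-hydroxy-3-methoxyphenyl)cyclohex-3-en-1-yl]-3-hydroxy-5-(4-hydroxy-3-methoxyphenyl)penta-2,4-dien-1-one (target), via magnesium dienolate 18 (not isolated), via chlorohydrin magnesium alkoxide 19 (not isolated), via bis-silyl diketone 20 (not isolated)
Conditions: 7 (2.2 equiv), TMPMgCl·LiCl (2.2 equiv), THF, −40 °C; 17, −78 → −20 °C; toluene, 50 °C; AcOH; then Bu4NF (3 equiv), THF, 0 °C
Reagents that add atoms: none
Why: Proposed new method: an aldol-triggered quasi-Favorskii (semipinacol) ring contraction in which the magnesium dienolate adds to the activated α-chloro ketone and, because the equatorial C2–Cl bond of the resulting chlorohydrin alkoxide is antiperiplanar to the C1–C7 ring bond (not to the oxygen, so no epoxide; not parallel to an enolate π-system, so no cyclopropanone), magnesium-assisted loss of chloride is concerted with 1,2-shift of the electron-rich benzylic C7 (retention) onto C2 (inversion), which closes the cyclohexene, creates the 1,3-diketone directly and places the acyl group cis to the migrated aryl carbon and trans to the dimethoxyphenyl carbon, the product being deprotonated at once to the diketonate (second equivalent of enolate) so the new α-centre cannot epimerise, after which fluoride in the same flask removes both silyl ethers; the closest known reactions are the Tiffeneau halohydrin ring contraction of 2-chlorocycloalkanones with Grignard reagents and the quasi-Favorskii contraction of α-halo cycloheptenones, neither shown with a ketone enolate as the nucleophile.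

## Compound list

1 | catechol (benzene-1,2-diol) | Oc1ccccc1O | starting material
2 | guaiacol (2-methoxyphenol) | COc1ccccc1O | intermediate
3 | 4-bromo-2-methoxyphenol | COc1cc(Br)ccc1O | intermediate
4 | 4-bromo-1,2-dimethoxybenzene | COc1ccc(Br)cc1OC | intermediate
5 | (4-bromo-2-methoxyphenoxy)triisopropylsilane | COc1cc(Br)ccc1O[Si](C(C)C)(C(C)C)C(C)C | intermediate
6 | methyl vinyl ketone (but-3-en-2-one) | CC(=O)C=C | starting material
7 | (E)-4-[3-methoxy-4-(triisopropylsilyloxy)phenyl]but-3-en-2-one | CC(=O)/C=C/c1ccc(O[Si](C(C)C)(C(C)C)C(C)C)c(OC)c1 | intermediate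
8 | cyclohept-4-en-1-one | O=C1CCC=CCC1 | starting material
9 | 2-[3-methoxy-4-(triisopropylsilyloxy)phenyl]cyclohept-4-en-1-one (racemic) | O=C1CCC=CCC1c1ccc(O[Si](C(C)C)(C(C)C)C(C)C)c(OC)c1 | intermediate
10 | lithium 7-[3-methoxy-4-(triisopropylsilyloxy)phenyl]cyclohepta-1,4-dien-1-olate (racemic) | [Li]OC1=CCC=CCC1c1ccc(O[Si](C(C)C)(C(C)C)C(C)C)c(OC)c1 | intermediate
11 | trimethyl({7-[3-methoxy-4-(triisopropylsilyloxy)phenyl]cyclohepta-1,4-dien-1-yl}oxy)silane (racemic) | C[Si](C)(C)OC1=CCC=CCC1c1ccc(O[Si](C(C)C)(C(C)C)C(C)C)c(OC)c1 | intermediate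
12 | 7-[3-methoxy-4-(triisopropylsilyloxy)phenyl]cyclohepta-2,4-dien-1-one (racemic) | O=C1C=CC=CCC1c1ccc(O[Si](C(C)C)(C(C)C)C(C)C)c(OC)c1 | intermediate
13 | (3,4-dimethoxyphenyl)lithium | [Li]c1ccc(OC)c(OC)c1 | intermediate
14 | (3,4-dimethoxyphenyl)zinc chloride | Cl[Zn]c1ccc(OC)c(OC)c1 | intermediate
15 | {[(3S)-3-(3,4-dimethoxyphenyl)-7-[3-methoxy-4-(triisopropylsilyloxy)phenyl]cyclohepta-1,4-dien-1-yl]oxy}trimethylsilane (both C7 epimers) | C[Si](C)(C)OC1=C[C@@H](c2ccc(OC)c(OC)c2)C=CCC1c1ccc(O[Si](C(C)C)(C(C)C)C(C)C)c(OC)c1 | intermediate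
16 | (2R,3R,7S)-2-chloro-3-(3,4-dimethoxyphenyl)-7-[3-methoxy-4-(triisopropylsilyloxy)phenyl]cyclohept-4-en-1-one (C7 epimer of 17) | O=C1[C@H](Cl)[C@@H](c2ccc(OC)c(OC)c2)C=CC[C@H]1c1ccc(O[Si](C(C)C)(C(C)C)C(C)C)c(OC)c1 | intermediate
17 | (2R,3R,7R)-2-chloro-3-(3,4-dimethoxyphenyl)-7-[3-methoxy-4-(triisopropylsilyloxy)phenyl]cyclohept-4-en-1-one | O=C1[C@H](Cl)[C@@H](c2ccc(OC)c(OC)c2)C=CC[C@@H]1c1ccc(O[Si](C(C)C)(C(C)C)C(C)C)c(OC)c1 | intermediate
18 | chloromagnesium (3E)-4-[3-methoxy-4-(triisopropylsilyloxy)phenyl]buta-1,3-dien-2-olate | Cl[Mg]OC(=C)/C=C/c1ccc(O[Si](C(C)C)(C(C)C)C(C)C)c(OC)c1 | intermediate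
19 | chloromagnesium (2R,3R,7R)-2-chloro-3-(3,4-dimethoxyphenyl)-7-[3-methoxy-4-(triisopropylsilyloxy)phenyl]-1-{(3E)-4-[3-methoxy-4-(triisopropylsilyloxy)phenyl]-2-oxobut-3-en-1-yl}cyclohept-4-en-1-olate (C1 not assigned; either face leads on) | Cl[Mg]OC1(CC(=O)/C=C/c2ccc(O[Si](C(C)C)(C(C)C)C(C)C)c(OC)c2)[C@H](Cl)[C@@H](c2ccc(OC)c(OC)c2)C=CC[C@@H]1c1ccc(O[Si](C(C)C)(C(C)C)C(C)C)c(OC)c1 | intermediate
20 | (2Z,4E)-1-[(1S,2S,6S)-2-(3,4-dimethoxyphenyl)-6-[3-methoxy-4-(triisopropylsilyloxy)phenyl]cyclohex-3-en-1-yl]-3-hydroxy-5-[3-methoxy-4-(triisopropylsilyloxy)phenyl]penta-2,4-dien-1-one | COc1cc(/C=C/C(O)=C/C(=O)[C@@H]2[C@@H](c3ccc(OC)c(OC)c3)C=CC[C@@H]2c2ccc(O[Si](C(C)C)(C(C)C)C(C)C)c(OC)c2)ccc1O[Si](C(C)C)(C(C)C)C(C)C | intermediate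
21 | (2Z,4E)-1-[(1S,2S,6S)-2-(3,4-dimethoxyphenyl)-6-(4-hydroxy-3-methoxyphenyl)cyclohex-3-en-1-yl]-3-hydroxy-5-(4-hydroxy-3-methoxyphenyl)penta-2,4-dien-1-one | COc1cc(/C=C/C(O)=C/C(=O)[C@@H]2[C@@H](c3ccc(OC)c(OC)c3)C=CC[C@@H]2c2ccc(O)c(OC)c2)ccc1O | target

## Step count

Total steps: 9. Longest linear sequence: 7 (steps 1, 2, 4, 6, 7, 8, 9).

## Three steps most likely to fail

**Step 9 (the new reaction).** Retro-aldol of 19, enolisation of 17 by the enolate, or a sluggish shift could defeat it. The fallback uses known chemistry and sets out from 17. MeMgBr (THF, −78 °C) adds to the ketone to give the bromomagnesium chlorohydrinate F1, which on warming in toluene undergoes the classical Tiffeneau halohydrin ring contraction to the methyl ketone F2, with the same inversion/retention course. Separately, a Heck reaction of 5 with methyl acrylate (C=CC(=O)OC) gives the silyl-protected methyl ferulate F3. Crossed Claisen condensation of the kinetic lithium enolate F4 of F2 (LiN(SiMe3)2, THF, −78 °C) with F3 gives 20, where the fallback comes back to the route; fluoride then gives 21.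

**Step 8.** Possible problems are 1,6- instead of 1,4-arylation, inefficient trapping of the enolate, or an unfavourable C7 equilibrium. The fallback sets out from 12 and the aryllithium 13. Quenching 13 with B(OiPr)3 and aqueous acid gives (3,4-dimethoxyphenyl)boronic acid F5. The Hayashi–Miyaura addition in its best-precedented aqueous form (Rh(acac)(C2H4)2, (S)-binap, dioxane/H2O, 100 °C) then gives the protonated adduct, ketone F6, as a mixture of C2 epimers. Kinetic enolisation and silylation of F6 on the CH2 side (LiN(iPr)2, TMSCl, THF, −78 °C) gives enol silane 15, where the fallback comes back to the route (NCS, then TsOH, as in step 8).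

**Step 7.** The regioselectivity of the kinetic enolisation of the α-aryl ketone is the weak point. The fallback reverses the order of arylation and dehydrogenation and sets out from 8. IBX (DMSO/toluene, 70 °C) dehydrogenates 8 to cyclohepta-2,4-dien-1-one F7. Its kinetic cross-conjugated zinc enolate F8 (LiN(iPr)2, THF, −78 °C; ZnCl2) is arylated with 5 under zerovalent palladium catalysis (Pd(dba)2, P(t-Bu)3, THF, 23 °C) to give 12, where the fallback comes back to the route.

## Further compounds

F1 | step 9 | bromomagnesium (2R,3R,7R)-2-chloro-3-(3,4-dimethoxyphenyl)-7-[3-methoxy-4-(triisopropylsilyloxy)phenyl]-1-methylcyclohept-4-en-1-olate (C1 not assigned) | Br[Mg]OC1(C)[C@H](Cl)[C@@H](c2ccc(OC)c(OC)c2)C=CC[C@@H]1c1ccc(O[Si](C(C)C)(C(C)C)C(C)C)c(OC)c1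
F2 | step 9 | 1-[(1S,2S,6S)-2-(3,4-dimethoxyphenyl)-6-[3-methoxy-4-(triisopropylsilyloxy)phenyl]cyclohex-3-en-1-yl]ethan-1-one | CC(=O)[C@@H]1[C@@H](c2ccc(OC)c(OC)c2)C=CC[C@@H]1c1ccc(O[Si](C(C)C)(C(C)C)C(C)C)c(OC)c1
F3 | step 9 | methyl (E)-3-[3-methoxy-4-(triisopropylsilyloxy)phenyl]prop-2-enoate | COC(=O)/C=C/c1ccc(O[Si](C(C)C)(C(C)C)C(C)C)c(OC)c1
F4 | step 9 | lithium 1-[(1S,2S,6S)-2-(3,4-dimethoxyphenyl)-6-[3-methoxy-4-(triisopropylsilyloxy)phenyl]cyclohex-3-en-1-yl]ethen-1-olate | [Li]OC(=C)[C@@H]1[C@@H](c2ccc(OC)c(OC)c2)C=CC[C@@H]1c1ccc(O[Si](C(C)C)(C(C)C)C(C)C)c(OC)c1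
F5 | step 8 | (3,4-dimethoxyphenyl)boronic acid | OB(O)c1ccc(OC)c(OC)c1
F6 | step 8 | (6R)-6-(3,4-dimethoxyphenyl)-2-[3-methoxy-4-(triisopropylsilyloxy)phenyl]cyclohept-4-en-1-one (both C2 epimers) | O=C1C[C@@H](c2ccc(OC)c(OC)c2)C=CCC1c1ccc(O[Si](C(C)C)(C(C)C)C(C)C)c(OC)c1
F7 | step 7 | cyclohepta-2,4-dien-1-one | O=C1C=CC=CCC1
F8 | step 7 | chlorozinc cyclohepta-1,4,6-trien-1-olate | Cl[Zn]OC1=CCC=CC=C1
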